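The route disconnects the C5 ketone on both sides, at C4–C5 and C5–C6 (chain numbered C1 = ArOCH2 to C7 = CMe2, exo-methylene on C3; the benzoate ring is a bystander and no ring is formed). One carbonylative Stille coupling joins a 2-substituted allyl chloride, CO and an isobutenylstannane. It exploits the C4 methylene of the C3=CH2 allyl unit, whose π-allyl has two identical CH2 termini, and delivers the skipped C3=CH2/C5=O/C6=C7 dienone under neutral conditions. The precursor is the (S)-allyl chloride already carrying the C2 hydroperoxide as a 2-methoxyprop-2-yl peroxyketal, installed by inverting displacement before any enone exists, so a single mild hydrolysis follows.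

Key step: step 9

Remark: Ar = 2-methoxy-4-(methoxycarbonyl)phenyl; hydroperoxide 9 is assumed not to be purchasable and is made in step 5; all peroxides (9, 10, 11, 16, 17) are to be handled cold and in solution.

Step 1
Reactants: 1 3-methylbut-2-en-1-ol (prenol)
Product: 2 [(2S)-3,3-dimethyloxiran-2-yl]methanol
Conditions: Ti(OiPr)4 (5 mol%), L-(+)-diethyl tartrate (6 mol%), t-BuOOH (anhydrous), 4 Å molecular sieves, CH2Cl2, −20 °C; water-free work-up
Reagents that add atoms: tert-butyl hydroperoxide, CC(C)(C)OO
Why: Katsuki–Sharpless asymmetric epoxidation of a primary allylic alcohol, in which the L-(+)-tartrate/Ti(OiPr)4 catalyst delivers the peroxide oxygen to the alkene face that gives the 2S epoxy alcohol (C3 carries two methyl groups and is not stereogenic).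

Step 2
Reactants: 2 [(2S)-3,3-dimethyloxiran-2-yl]methanol; 3 methyl vanillate
Product: 4 methyl 4-{[(2S)-3,3-dimethyloxiran-2-yl]methoxy}-3-methoxybenzoate
Conditions: PPh3, DIAD, THF, 0 °C to rt
Reagents that add atoms: none
Why: Mitsunobu etherification, in which the phenol displaces the activated primary hydroxyl at C1 by SN2, so the epoxide and its C2 stereocentre are not involved.

Step 3
Reactants: 4 methyl 4-{[(2S)-3,3-dimethyloxiran-2-yl]methoxy}-3-methoxybenzoate
Product: 6 methyl 4-{[(2R)-2-hydroxy-3-methylbut-3-en-1-yl]oxy}-3-methoxybenzoate, via allyl trimethylsilyl ether 5 (not isolated)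
Conditions: TMSOTf, DBU, toluene, 0 °C to rt; then 1 M HCl, THF, 0 °C
Reagents that add atoms: none
Why: Silyl triflate/amidine isomerisation of an epoxide to an allyl silyl ether, in which TMSOTf ionises the tertiary C3–O bond and DBU removes a methyl proton to give the isopropenyl group; the C2–O bond is never broken, so C2 keeps its spatial arrangement (the descriptor changes from S to R only through the CIP ranking), and dilute acid then cleaves the silyl ether.

Step 4
Reactants: 6 methyl 4-{[(2R)-2-hydroxy-3-methylbut-3-en-1-yl]oxy}-3-methoxybenzoate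
Product: 7 methyl 3-methoxy-4-{[(2R)-2-(methanesulfonyloxy)-3-methylbut-3-en-1-yl]oxy}benzoate
Conditions: Ms2O, Et3N, CH2Cl2, −20 to 0 °C; used crude
Reagents that add atoms: methanesulfonic anhydride, CS(=O)(=O)OS(C)(=O)=O
Why: O-sulfonylation of a secondary alcohol (mesylate formation) with retention at C2, using the anhydride so that no chloride is present to start an allylic substitution.

Step 5
Reactants: 8 2,3-dimethylbut-2-ene
Product: 9 2-hydroperoxy-2-methoxypropane (2-methoxyprop-2-yl hydroperoxide)
Conditions: O3, CH2Cl2–MeOH, −78 °C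
Reagents that add atoms: ozone, [O-][O+]=O; methanol, CO
Why: Ozonolysis in a participating solvent (Criegee mechanism with solvent capture), in which the symmetrical alkene is cleaved to acetone and a fragment that adds methanol to give the α-methoxy hydroperoxide.

Step 6
Reactants: 7 methyl 3-methoxy-4-{[(2R)-2-(methanesulfonyloxy)-3-methylbut-3-en-1-yl]oxy}benzoate; 9 2-hydroperoxy-2-methoxypropane
Product: 10 methyl 3-methoxy-4-{[(2S)-2-[(2-methoxypropan-2-yl)peroxy]-3-methylbut-3-en-1-yl]oxy}benzoate
Conditions: CsOH·H2O, DMF, 0 °C to rt
Reagents that add atoms: none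
Why: Peroxide O-alkylation by SN2, in which the peroxy anion of 9 attacks the allylic C2 from the side opposite the mesylate and inverts it from R to S, while the weakly basic, non-hydroxidic nucleophile should spare the methyl ester.

Step 7
Reactants: 10 methyl 3-methoxy-4-{[(2S)-2-[(2-methoxypropan-2-yl)peroxy]-3-methylbut-3-en-1-yl]oxy}benzoate
Product: 11 methyl 4-{[(2S)-3-(chloromethyl)-2-[(2-methoxypropan-2-yl)peroxy]but-3-en-1-yl]oxy}-3-methoxybenzoate
Conditions: NCS, PhSeCl (10 mol%), CH2Cl2, 0 °C to rt
Reagents that add atoms: N-chlorosuccinimide, O=C1CCC(=O)N1Cl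
Why: Selenium-catalysed ene-type allylic chlorination, in which chlorine goes to the terminal CH2 and the double bond moves into the former methyl group, the only other allylic hydrogen (C2–H) being a deactivated oxygen-bearing methine; the neutral anhydrous medium should leave the peroxyketal and C2 untouched.

Step 8
Reactants: 12 1-bromo-2-methylprop-1-ene
Product: 14 tributyl(2-methylprop-1-enyl)stannane, via isobutenylmagnesium bromide 13 (not isolated)
Conditions: Mg, THF, reflux; then Bu3SnCl, 0 °C to rt
Reagents that add atoms: tributyltin chloride, CCCC[Sn](Cl)(CCCC)CCCC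
Why: Grignard formation from the alkenyl bromide followed by transmetalation to tin (substitution of chloride in Bu3SnCl), with no geometric issue because the alkene terminus carries two methyl groups.

Step 9
Reactants: 11 methyl 4-{[(2S)-3-(chloromethyl)-2-[(2-methoxypropan-2-yl)peroxy]but-3-en-1-yl]oxy}-3-methoxybenzoate; 15 carbon monoxide; 14 tributyl(2-methylprop-1-enyl)stannane
Product: 16 methyl 3-methoxy-4-{[(2S)-2-[(2-methoxypropan-2-yl)peroxy]-7-methyl-3-methylidene-5-oxooct-6-en-1-yl]oxy}benzoate
Conditions: Pd2(dba)3·CHCl3 (2.5 mol%), PPh3 (10 mol%), CO (3 atm), THF, 45 °C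
Reagents that add atoms: none
Why: Oxidative addition of the allylic C–Cl bond of 11 to zerovalent palladium gives the η3-allyl complex (allyl)PdCl(PPh3), CO inserts to give the acyl complex RCH2C(O)PdCl(PPh3), the isobutenyl group moves from tin to palladium and reductive elimination forms C4–C5 and C5–C6 in one operation, releasing Bu3SnCl. The closest known reaction type is the carbonylative Stille coupling of allyl chlorides with alkenylstannanes to allyl vinyl ketones. No ring is closed and no stereocentre is created; C2 lies outside the allyl system and keeps its S configuration. Regiochemistry cannot go wrong because both allyl termini (C4 and the exo-methylene carbon) are CH2 groups, so either insertion site gives the same constitution. The step needs CO insertion to outrun direct allyl–alkenyl coupling, which the CO pressure secures, and needs the C3=CH2/C5=O/C6=C7 array to stay unconjugated, which the neutral, base-free medium secures. The peroxyketal is a spectator of a class known to survive Stille-type couplings when little free phosphine is present (two PPh3 per palladium), and the primary allylic chloride should ionise far faster than the allylic C2–O bond.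

Step 10
Reactants: 16 methyl 3-methoxy-4-{[(2S)-2-[(2-methoxypropan-2-yl)peroxy]-7-methyl-3-methylidene-5-oxooct-6-en-1-yl]oxy}benzoate
Product: 17 methyl 4-{[(2S)-2-hydroperoxy-7-methyl-3-methylidene-5-oxooct-6-en-1-yl]oxy}-3-methoxybenzoate (target)
Conditions: AcOH–THF–H2O (4:2:1), rt
Reagents that add atoms: none
Why: Acid-catalysed hydrolysis of the mixed peroxyketal (acetal cleavage), in which the 2-methoxyprop-2-yl group leaves as acetone and methanol while the O–O bond and C2 are untouched; the weak acid is not expected to conjugate the skipped dienone.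

Compound list
1 | 3-methylbut-2-en-1-ol (prenol) | CC(C)=CCO | starting material
2 | [(2S)-3,3-dimethyloxiran-2-yl]methanol | CC1(C)O[C@H]1CO | intermediate
3 | methyl vanillate (methyl 4-hydroxy-3-methoxybenzoate) | COC(=O)c1ccc(O)c(OC)c1 | starting material
4 | methyl 4-{[(2S)-3,3-dimethyloxiran-2-yl]methoxy}-3-methoxybenzoate | CC1(C)O[C@H]1COc1ccc(C(=O)OC)cc1OC | intermediate
5 | methyl 3-methoxy-4-{[(2R)-3-methyl-2-(trimethylsilyloxy)but-3-en-1-yl]oxy}benzoate | C=C(C)[C@H](COc1ccc(C(=O)OC)cc1OC)O[Si](C)(C)C | intermediate
6 | methyl 4-{[(2R)-2-hydroxy-3-methylbut-3-en-1-yl]oxy}-3-methoxybenzoate | C=C(C)[C@H](COc1ccc(C(=O)OC)cc1OC)O | intermediate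
7 | methyl 3-methoxy-4-{[(2R)-2-(methanesulfonyloxy)-3-methylbut-3-en-1-yl]oxy}benzoate | C=C(C)[C@H](COc1ccc(C(=O)OC)cc1OC)OS(C)(=O)=O | intermediate
8 | 2,3-dimethylbut-2-ene | CC(C)=C(C)C | starting material
9 | 2-hydroperoxy-2-methoxypropane | COC(C)(C)OO | intermediate
10 | methyl 3-methoxy-4-{[(2S)-2-[(2-methoxypropan-2-yl)peroxy]-3-methylbut-3-en-1-yl]oxy}benzoate | C=C(C)[C@@H](COc1ccc(C(=O)OC)cc1OC)OOC(C)(C)OC | intermediate
11 | methyl 4-{[(2S)-3-(chloromethyl)-2-[(2-methoxypropan-2-yl)peroxy]but-3-en-1-yl]oxy}-3-methoxybenzoate | C=C(CCl)[C@@H](COc1ccc(C(=O)OC)cc1OC)OOC(C)(C)OC | intermediate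
12 | 1-bromo-2-methylprop-1-ene | CC(C)=CBr | starting material
13 | (2-methylprop-1-enyl)magnesium bromide | CC(C)=C[Mg]Br | intermediate
14 | tributyl(2-methylprop-1-enyl)stannane | CC(C)=C[Sn](CCCC)(CCCC)CCCC | intermediate
15 | carbon monoxide | [C-]#[O+] | starting material
16 | methyl 3-methoxy-4-{[(2S)-2-[(2-methoxypropan-2-yl)peroxy]-7-methyl-3-methylidene-5-oxooct-6-en-1-yl]oxy}benzoate | C=C(CC(=O)C=C(C)C)[C@@H](COc1ccc(C(=O)OC)cc1OC)OOC(C)(C)OC | intermediate
17 | methyl 4-{[(2S)-2-hydroperoxy-7-methyl-3-methylidene-5-oxooct-6-en-1-yl]oxy}-3-methoxybenzoate | C=C(CC(=O)C=C(C)C)[C@@H](COc1ccc(C(=O)OC)cc1OC)OO | target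

Total step count: 10. Longest linear sequence: 8 steps (1, 2, 3, 4, 6, 7, 9, 10); steps 5 and 8 are side branches.

Steps most likely to fail

Step 9. The O–O bond or the allylic C2–O bond may be attacked by zerovalent palladium or phosphine, CO insertion may lose to direct allyl–alkenyl coupling, or the β,γ-enone may drift into conjugation during the reaction or tin removal. The fallback sets out from 11 and returns at 16, building only C4–C5 and leaving C5 at the alcohol level until the end. Indium-mediated Barbier allylation of 3-methylbut-2-enal with 11 (In powder, NaI, DMF, rt) should give the C5 carbinol as a mixture of C5 epimers, methyl 4-{[(2S)-5-hydroxy-2-[(2-methoxypropan-2-yl)peroxy]-7-methyl-3-methylideneoct-6-en-1-yl]oxy}-3-methoxybenzoate F1. Because the allyl unit has identical CH2 termini, the constitution is again unambiguous. Oxidation with Dess–Martin periodinane (NaHCO3, CH2Cl2, 0 °C) should then give 16 without base.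

Step 6. Substitution at the hindered, β-oxygenated C2 may be slow and lose to attack at the alkene terminus with allylic transposition, to elimination, or to base-induced fragmentation of the secondary peroxide once formed. The fallback sets out from 3 and returns at 10, replacing nucleophilic substitution by an ene oxygenation followed by resolution. O-Alkylation of 3 with prenyl bromide (K2CO3, DMF, rt) gives methyl 3-methoxy-4-[(3-methylbut-2-en-1-yl)oxy]benzoate, the prenyl ether F2. A Schenck ene reaction with singlet oxygen (O2, tetraphenylporphyrin, visible light, CH2Cl2, 0 °C) should place the hydroperoxide on C2 with the double bond shifting into a methyl group, giving the racemic hydroperoxide F3. Protection with 2-methoxypropene and catalytic PPTS (CH2Cl2, 0 °C) gives the racemic peroxyketal F4, which is resolved by preparative HPLC on a chiral stationary phase; the S enantiomer is 10.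

Step 7. Hydrogen loss may occur from C2–H instead of the methyl group, the electron-rich arene may be chlorinated, or adventitious acid may strip the peroxyketal. The fallback sets out from 10 and returns at 11, separating C–H oxidation from C–Cl formation. Allylic oxidation of the methyl group with SeO2 (catalytic) and t-BuOOH (CH2Cl2, rt), an ene/[2,3] sequence that keeps the alkene in place, should give methyl 4-{[(2S)-3-(hydroxymethyl)-2-[(2-methoxypropan-2-yl)peroxy]but-3-en-1-yl]oxy}-3-methoxybenzoate, the allylic alcohol F5. MsCl, LiCl and 2,4,6-collidine in DMF at 0 °C then convert the primary allylic alcohol to chloride 11.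

Further compounds
F1 | step 9 | methyl 4-{[(2S)-5-hydroxy-2-[(2-methoxypropan-2-yl)peroxy]-7-methyl-3-methylideneoct-6-en-1-yl]oxy}-3-methoxybenzoate (C5 epimers) | C=C(CC(O)C=C(C)C)[C@@H](COc1ccc(C(=O)OC)cc1OC)OOC(C)(C)OC
F2 | step 6 | methyl 3-methoxy-4-[(3-methylbut-2-en-1-yl)oxy]benzoate | CC(C)=CCOc1ccc(C(=O)OC)cc1OC
F3 | step 6 | racemic methyl 4-[(2-hydroperoxy-3-methylbut-3-en-1-yl)oxy]-3-methoxybenzoate | C=C(C)C(COc1ccc(C(=O)OC)cc1OC)OO
F4 | step 6 | racemic methyl 3-methoxy-4-({2-[(2-methoxypropan-2-yl)peroxy]-3-methylbut-3-en-1-yl}oxy)benzoate | C=C(C)C(COc1ccc(C(=O)OC)cc1OC)OOC(C)(C)OC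
F5 | step 7 | methyl 4-{[(2S)-3-(hydroxymethyl)-2-[(2-methoxypropan-2-yl)peroxy]but-3-en-1-yl]oxy}-3-methoxybenzoate | C=C(CO)[C@@H](COc1ccc(C(=O)OC)cc1OC)OOC(C)(C)OC
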